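Ring B, the resorcinol ring fused to the seven-membered ring, has its hydroxyls at C7 and C9 and its two ring-fusion carbons C5a and C9a side by side (dibenzo[a,d][7]annulene numbering): the imprint of an acetoacetyl chain on C9a folded onto a ketone at C5a. Everything rests on disconnecting the C5a–C6 bond. Hydroxide unmasks a cyclohepta-fused 2-methyl-4-pyranone as a 1,3,5-triketone whose methyl carbon closes ring B by aldol condensation and aromatization in one operation. The precursor is an enantiopure benzocycloheptene bearing the 2,4-dimethoxyphenyl stereocentre, a dioxolane at the future C5 and, as a handle for the second dihydrobenzofuran, a bromine on ring A.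

Key step: step 9

Remarks on the chemistry and on locants:
- Bicyclic compounds use benzo[7]annulene numbering: arene C1–C4, C5 is the dioxolane carbon, C6 the ketone, C8 the aryl-bearing carbon, C9 the benzylic CH2.
- Tricyclic compounds use dibenzo[a,d][7]annulene numbering: ring A is C1–C4, C5 lies between the two arenes, ring B is C6–C9, C10 is the aryl-bearing carbon, C11 the CH2.
- In the first dihydrobenzofuran (O on C4, C-3 = C5) the anisyl-bearing carbon is C2′. In the second (O on C2, attached at C1) the carbons are C2″ (anisyl) and C3″ (3,5-dimethoxyphenyl).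
- The aryl-bearing centre keeps one spatial arrangement throughout; its CIP label changes from S to R only because the priorities of its neighbours change.
- Assumption: 3, 22 and 26 are taken as commercial; the facial selectivity of both dihydrobenzofuran annulations is substrate-controlled, as argued at steps 14 and 18.

Step 1
Reactants: 1 1-allyl-3,5-dimethoxybenzene
Product: 2 3-allyl-2,4-dibromo-1,5-dimethoxybenzene
Conditions: NBS (2.1 equiv), MeCN, 0 °C → rt, dark
Reagents that add atoms: N-bromosuccinimide, O=C1CCC(=O)N1Br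
Why: Electrophilic aromatic bromination should take both positions ortho to the allyl group (each para to one methoxy and ortho to the other) and leave the hindered position between the methoxy groups, the activated arene reacting far faster than the isolated alkene under ionic conditions.

Step 2
Reactants: 2 3-allyl-2,4-dibromo-1,5-dimethoxybenzene; 3 N,N'-dimethoxy-N,N'-dimethyloxamide
Product: 4 2-(2-allyl-3-bromo-4,6-dimethoxyphenyl)-N-methoxy-N-methyl-2-oxoacetamide
Conditions: n-BuLi (1.0 equiv), THF, −78 °C; cannulate into 3 (1.5 equiv), THF, −78 → 0 °C; aq. NH4Cl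
Reagents that add atoms: none
Why: Bromine–lithium exchange on the symmetric dibromide can give only one monolithio species and a second exchange is disfavoured, and the aryllithium should acylate the oxamide once because the chelated tetrahedral adduct persists until work-up (Weinreb-type acylation).

Step 3
Reactants: 4 2-(2-allyl-3-bromo-4,6-dimethoxyphenyl)-N-methoxy-N-methyl-2-oxoacetamide
Product: 5 2-(2-allyl-3-bromo-4,6-dimethoxyphenyl)-N-methoxy-N-methyl-1,3-dioxolane-2-carboxamide
Conditions: TMSOCH2CH2OTMS (3 equiv), TMSOTf (10 mol %), CH2Cl2, −78 → 0 °C; pyridine quench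
Reagents that add atoms: 1,2-bis(trimethylsilyloxy)ethane, C[Si](C)(C)OCCO[Si](C)(C)C
Why: Silyl triflate-catalysed ketalization under aprotic conditions is the method of choice for hindered ketones, the ketone is activated by the neighbouring amide carbonyl, and irreversible formation of hexamethyldisiloxane should drive the di-ortho-substituted aryl ketone to the dioxolane without touching alkene, aryl bromide or amide.

Step 4
Reactants: 5 2-(2-allyl-3-bromo-4,6-dimethoxyphenyl)-N-methoxy-N-methyl-1,3-dioxolane-2-carboxamide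
Product: 6 1-[2-(2-allyl-3-bromo-4,6-dimethoxyphenyl)-1,3-dioxolan-2-yl]prop-2-en-1-one
Conditions: CH2=CHMgBr (2 equiv), THF, −78 → 0 °C; inverse quench into cold 1 M HCl
Reagents that add atoms: vinylmagnesium bromide, C=C[Mg]Br
Why: Weinreb ketone synthesis, in which the magnesium chelate prevents over-addition and the cold acidic inverse quench protonates the released N,O-dimethylhydroxylamine before it can add to the vinyl ketone.

Step 5
Reactants: 6 1-[2-(2-allyl-3-bromo-4,6-dimethoxyphenyl)-1,3-dioxolan-2-yl]prop-2-en-1-one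
Product: 7 1-bromo-2,4-dimethoxy-9H-spiro[benzo[7]annulene-5,2'-[1,3]dioxolan]-6-one
Conditions: second-generation Grubbs catalyst RuCl2(=CHPh)(H2IMes)(PCy3) (5 mol %), 1,4-benzoquinone (10 mol %), CH2Cl2 (5 mM), 40 °C
Reagents that add atoms: none
Why: Ring-closing metathesis should start at the terminal allyl alkene and close onto the vinyl ketone to give the seven-membered cis-enone with loss of ethylene, benzoquinone suppressing ruthenium hydride isomerization of the allylarene.

Step 6
Reactants: 7 1-bromo-2,4-dimethoxy-9H-spiro[benzo[7]annulene-5,2'-[1,3]dioxolan]-6-one; 8 2,4-dimethoxyphenylboronic acid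
Product: 9 (8S)-1-bromo-8-(2,4-dimethoxyphenyl)-2,4-dimethoxy-8,9-dihydro-7H-spiro[benzo[7]annulene-5,2'-[1,3]dioxolan]-6-one
Conditions: Rh(acac)(C2H4)2 (3 mol %), (S)-BINAP (3.6 mol %), 8 (3 equiv), dioxane/H2O 10:1, 100 °C
Reagents that add atoms: none
Why: Hayashi–Miyaura conjugate addition, in which the aryl–rhodium–(S)-BINAP species should add to the same enone face as in 2-cycloheptenone (which gives (S)-3-arylcycloheptanones) and so set C8 as S, while the aryl bromide is inert to monovalent rhodium and the base-free medium avoids deconjugation of the enone.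

Step 7
Reactants: 9 (8S)-1-bromo-8-(2,4-dimethoxyphenyl)-2,4-dimethoxy-8,9-dihydro-7H-spiro[benzo[7]annulene-5,2'-[1,3]dioxolan]-6-one
Product: 10 (8S)-1-bromo-8-(2,4-dimethoxyphenyl)-2,4-dimethoxy-6-(trimethylsilyloxy)-8,9-dihydrospiro[benzo[7]annulene-5,2'-[1,3]dioxolane]
Conditions: LiN(SiMe3)2 (1.2 equiv), THF, −78 °C; TMSCl, Et3N, −78 → 0 °C; pentane, aq. NaHCO3
Reagents that add atoms: chlorotrimethylsilane, C[Si](C)(C)Cl
Why: Enolization and O-silylation can occur only toward C7, because the other α-carbon is the quaternary dioxolane carbon, and C8 carries no acidifying group.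

Step 8
Reactants: 10 (8S)-1-bromo-8-(2,4-dimethoxyphenyl)-2,4-dimethoxy-6-(trimethylsilyloxy)-8,9-dihydrospiro[benzo[7]annulene-5,2'-[1,3]dioxolane]; 11 2,2,6-trimethyl-4H-1,3-dioxin-4-one
Product: 13 cyclohepta-fused 2-methyl-4-pyranone (aryl-bearing carbon R), via silyloxy-dihydropyranone cycloadduct 12 (not isolated)
Conditions: 11 (4 equiv, slow addition), toluene, 110 °C; then CSA (10 mol %), 4 Å MS, toluene, rt
Reagents that add atoms: none
Why: Thermal retro-[4+2] of 11 releases acetylketene, which should undergo hetero-Diels–Alder addition to the enol silane (C–C bond to C7, C–O bond to C6), and anhydrous acid then eliminates trimethylsilanol to the 4-pyranone while the dioxolane, with no water present, stays closed.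

Step 9
Reactants: 13 cyclohepta-fused 2-methyl-4-pyranone (aryl-bearing carbon R)
Product: 15 (10R)-1-bromo-10-(2,4-dimethoxyphenyl)-2,4-dimethoxy-10,11-dihydrospiro[dibenzo[a,d][7]annulene-5,2'-[1,3]dioxolane]-7,9-diol, via 1,3,5-triketone 14 (not isolated)
Conditions: Ba(OH)2·8H2O (5 equiv), dioxane/H2O 1:1 (degassed), 90 °C; then CO2, 0 °C
Reagents that add atoms: barium hydroxide, [Ba+2].[OH-].[OH-] (hydroxide can supply one resorcinol oxygen while the former ring oxygen leaves as water; no net gain of atoms)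
Why: Hydroxide should add in conjugate fashion to the pyranone at its less hindered methyl-bearing carbon and open the ring to the enolates of triketone 14, in which the cycloheptanone carbonyl is the only ketone outside the acetylacetone-type enolate. The terminal methyl carbon then adds to that carbonyl, water is lost and the cyclohexadienone tautomerizes to the resorcinol, an irreversible sink for the reversible opening and aldol steps; the closest known reaction type is the base-induced conversion of 2,6-dimethyl-4-pyranone through heptane-2,4,6-trione into orcinol. Ring B closes by a 6-(enolexo)-exo-trig aldol addition that forms the C5a–C6 bond. No stereocentre is created, and the aryl-bearing carbon, a benzylic C–H with neither a carbonyl nor a leaving group on it, should not epimerize. The selectivity needed is chemoselectivity between this aldol and other aldol or retro-Claisen pathways: the spiro-dioxolane carbon has no hydrogen and so cannot enolize or act as a rival nucleophile, every other aldol would give a four-membered ring, and only the six-membered product can aromatize. The aryl bromide and methyl ethers are inert to aqueous barium hydroxide, and neutralization with carbon dioxide spares the acid-labile dioxolane.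

Step 10
Reactants: 15 (10R)-1-bromo-10-(2,4-dimethoxyphenyl)-2,4-dimethoxy-10,11-dihydrospiro[dibenzo[a,d][7]annulene-5,2'-[1,3]dioxolane]-7,9-diol
Product: 17 (10R)-1-bromo-10-(2,4-dimethoxyphenyl)-2,4,7,9-tetramethoxy-10,11-dihydro-5H-dibenzo[a,d][7]annulen-5-one, via tetramethoxy dioxolane 16 (not isolated)
Conditions: MeI (6 equiv), K2CO3, acetone, 50 °C; evaporate; then 2 M HCl/THF 1:4, rt
Reagents that add atoms: iodomethane, CI
Why: Williamson O-methylation of the two phenols is followed by acid hydrolysis of the dioxolane, which is fast because the oxocarbenium ion is stabilized by the ortho and para methoxy groups of ring A.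

Step 11
Reactants: 17 (10R)-1-bromo-10-(2,4-dimethoxyphenyl)-2,4,7,9-tetramethoxy-10,11-dihydro-5H-dibenzo[a,d][7]annulen-5-one
Product: 18 (10R)-1-bromo-10-(2,4-dimethoxyphenyl)-4-hydroxy-2,7,9-trimethoxy-10,11-dihydro-5H-dibenzo[a,d][7]annulen-5-one
Conditions: BCl3 (1.5 equiv), CH2Cl2, −78 → 0 °C; aq. NaHCO3
Reagents that add atoms: none
Why: Chelation-controlled demethylation: boron bound to the C5 ketone reaches only the C4 methoxy group through a six-membered chelate, since ring B has hydrogen ortho to the carbonyl and all other methoxy groups are remote.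

Step 12
Reactants: 18 (10R)-1-bromo-10-(2,4-dimethoxyphenyl)-4-hydroxy-2,7,9-trimethoxy-10,11-dihydro-5H-dibenzo[a,d][7]annulen-5-one
Product: 20 (10R)-1-bromo-10-(2,4-dimethoxyphenyl)-2,7,9-trimethoxy-5-(4-methylbenzenesulfonyl)-10,11-dihydro-5H-dibenzo[a,d][7]annulen-4-ol (C5 epimers), via ortho-hydroxybenzhydrol 19 (not isolated)
Conditions: NaBH4, THF/MeOH, 0 °C → rt; then TolSO2Na (3 equiv), HCO2H/H2O, CH2Cl2, rt
Reagents that add atoms: sodium p-toluenesulfinate, Cc1ccc(cc1)S(=O)[O-].[Na+]
Why: Hydride reduction gives the ortho-hydroxybenzhydrol, whose strongly stabilized benzylic cation is captured at sulfur by sulfinate (SN1) to give the base-labile ortho-quinone methide precursor; the configuration at C5 is irrelevant because it becomes planar in step 14.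

Step 13
Reactants: 21 4-methoxybenzyl bromide; 22 tetrahydrothiophene
Product: 23 1-(4-methoxybenzyl)tetrahydrothiophen-1-ium bromide
Conditions: acetone, rt; filter
Reagents that add atoms: none
Why: SN2 S-alkylation of the sulfide by the activated benzylic bromide gives the crystalline sulfonium salt.

Step 14
Reactants: 20 (10R)-1-bromo-10-(2,4-dimethoxyphenyl)-2,7,9-trimethoxy-5-(4-methylbenzenesulfonyl)-10,11-dihydro-5H-dibenzo[a,d][7]annulen-4-ol; 23 1-(4-methoxybenzyl)tetrahydrothiophen-1-ium bromide
Product: 25 bromo trans-dihydrobenzofuran (5R,10R,2′R), via ortho-quinone methide 24 (not isolated)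
Conditions: 23 (2 equiv), Cs2CO3 (3 equiv), MeCN/CH2Cl2, 0 °C → rt
Reagents that add atoms: none
Why: Base-induced 1,4-elimination of sulfinate gives the ortho-quinone methide, the sulfonium ylide adds to C5 and the phenoxide displaces tetrahydrothiophene (formal [4+1] annulation); attack on the face opposite the pseudoaxial C10 aryl group should set C5 as R, and closure through the anti betaine should give the trans C2′ centre (R).

Step 15
Reactants: 25 bromo trans-dihydrobenzofuran (5R,10R,2′R); 26 3,5-dimethoxybenzoyl chloride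
Product: 27 C1 3,5-dimethoxybenzoyl ketone (5R,10R,2′R)
Conditions: n-BuLi (1.1 equiv), THF, −78 °C, 10 min; cannulate into 26 (2 equiv), THF, −78 → 0 °C
Reagents that add atoms: none
Why: Bromine–lithium exchange at −78 °C is faster than any benzylic deprotonation, and acylation of the hindered aryllithium should stop at the di-ortho-substituted benzophenone, which resists a second addition.

Step 16
Reactants: 27 C1 3,5-dimethoxybenzoyl ketone (5R,10R,2′R)
Product: 28 C2 phenol of the C1 3,5-dimethoxybenzoyl ketone (5R,10R,2′R)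
Conditions: BCl3 (1.5 equiv), CH2Cl2, −78 → −20 °C; aq. NaHCO3
Reagents that add atoms: none
Why: Chelation-controlled demethylation again: only the C2 methoxy group is ortho to the new ketone, and the low temperature should limit ionization of the benzylic C2′–O bond, which would in any case re-close to the trans isomer.

Step 17
Reactants: 28 C2 phenol of the C1 3,5-dimethoxybenzoyl ketone (5R,10R,2′R)
Product: 30 C1 aryl(tosyl)methyl phenol (5R,10R,2′R; sulfone carbon epimers), via ortho-hydroxybenzhydrol 29 (not isolated)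
Conditions: LiAlH4, THF, 0 °C; aq. NaOH work-up, filter; then TolSO2Na (3 equiv), HCO2H/H2O, CH2Cl2, rt
Reagents that add atoms: sodium p-toluenesulfinate, Cc1ccc(cc1)S(=O)[O-].[Na+]
Why: The hindered ortho-hydroxy ketone is reduced by the stronger hydride donor, and the resulting benzhydrol undergoes SN1 substitution by sulfinate through its stabilized cation, as in step 12.

Step 18
Reactants: 30 C1 aryl(tosyl)methyl phenol (5R,10R,2′R); 23 1-(4-methoxybenzyl)tetrahydrothiophen-1-ium bromide
Product: 32 octa-O-methyl ether of the target (5R,10R,2′R,2″R,3″R), via ortho-quinone methide 31 (not isolated)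
Conditions: 23 (2 equiv), Cs2CO3 (3 equiv), MeCN/CH2Cl2, 0 °C → rt
Reagents that add atoms: none
Why: The same ortho-quinone methide and sulfonium ylide [4+1] annulation: the methide should place its aryl group syn to the carbonyl to avoid the C11 methylene, the ylide should add from the face opposite the C10 aryl group, which sets C3″ as R, and anti betaine closure should give trans C2″ (R).

Step 19
Reactants: 32 octa-O-methyl ether of the target (5R,10R,2′R,2″R,3″R)
Product: 33 CNP0154047.1 (5R,10R,2′R,2″R,3″R)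
Conditions: BBr3 (20 equiv), CH2Cl2, −78 °C → rt; MeOH, then H2O
Reagents that add atoms: none
Why: Lewis acid cleavage of all eight aryl methyl ethers; any reversible opening of a benzylic dihydrofuran C–O bond should re-close to the thermodynamically preferred trans ring, and no C–H stereocentre is ionizable.

Compound list
1 | 1-allyl-3,5-dimethoxybenzene | C=CCc1cc(OC)cc(OC)c1 | starting material
2 | 3-allyl-2,4-dibromo-1,5-dimethoxybenzene | C=CCc1c(Br)c(OC)cc(OC)c1Br | intermediate
3 | N,N'-dimethoxy-N,N'-dimethyloxamide | CON(C)C(=O)C(=O)N(C)OC | starting material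
4 | 2-(2-allyl-3-bromo-4,6-dimethoxyphenyl)-N-methoxy-N-methyl-2-oxoacetamide | C=CCc1c(Br)c(OC)cc(OC)c1C(=O)C(=O)N(C)OC | intermediate
5 | 2-(2-allyl-3-bromo-4,6-dimethoxyphenyl)-N-methoxy-N-methyl-1,3-dioxolane-2-carboxamide | C=CCc1c(Br)c(OC)cc(OC)c1C1(OCCO1)C(=O)N(C)OC | intermediate
6 | 1-[2-(2-allyl-3-bromo-4,6-dimethoxyphenyl)-1,3-dioxolan-2-yl]prop-2-en-1-one | C=CCc1c(Br)c(OC)cc(OC)c1C1(OCCO1)C(=O)C=C | intermediate
7 | 1-bromo-2,4-dimethoxy-9H-spiro[benzo[7]annulene-5,2'-[1,3]dioxolan]-6-one (C7=C8 cis-enone) | COc1cc(OC)c2c(c1Br)CC=CC(=O)C21OCCO1 | intermediate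
8 | 2,4-dimethoxyphenylboronic acid | COc1ccc(B(O)O)c(OC)c1 | starting material
9 | (8S)-1-bromo-8-(2,4-dimethoxyphenyl)-2,4-dimethoxy-8,9-dihydro-7H-spiro[benzo[7]annulene-5,2'-[1,3]dioxolan]-6-one | COc1cc(OC)c2c(c1Br)C[C@H](c1ccc(OC)cc1OC)CC(=O)C21OCCO1 | intermediate
10 | (8S)-1-bromo-8-(2,4-dimethoxyphenyl)-2,4-dimethoxy-6-(trimethylsilyloxy)-8,9-dihydrospiro[benzo[7]annulene-5,2'-[1,3]dioxolane] | COc1cc(OC)c2c(c1Br)C[C@H](c1ccc(OC)cc1OC)C=C(O[Si](C)(C)C)C21OCCO1 | intermediate
11 | 2,2,6-trimethyl-4H-1,3-dioxin-4-one | CC1=CC(=O)OC(C)(C)O1 | starting material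
12 | cycloadduct: 6-methyl-2-(trimethylsilyloxy)-2,3-dihydro-4H-pyran-4-one fused through its C2–C3 bond to C6–C7 of the benzocycloheptene (aryl-bearing carbon S; the two new ring-fusion centres as formed) | COc1cc(OC)c2c(c1Br)C[C@H](c1ccc(OC)cc1OC)C1C(=O)C=C(C)OC1(O[Si](C)(C)C)C21OCCO1 | intermediate (not isolated)
13 | cyclohepta-fused pyranone: 2-methyl-4H-pyran-4-one whose C5 is bonded to the (R)-CH(2,4-dimethoxyphenyl) carbon and whose C6 is bonded to the spiro-dioxolane carbon of the 1-bromo-2,4-dimethoxybenzocycloheptene | COc1cc(OC)c2c(c1Br)C[C@H](c1ccc(OC)cc1OC)C1=C(OC(C)=CC1=O)C21OCCO1 | intermediate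
14 | (8S)-7-acetoacetyl-1-bromo-8-(2,4-dimethoxyphenyl)-2,4-dimethoxy-8,9-dihydro-7H-spiro[benzo[7]annulene-5,2'-[1,3]dioxolan]-6-one (enol and enolate forms, C7 not fixed) | COc1cc(OC)c2c(c1Br)C[C@H](c1ccc(OC)cc1OC)C(C(=O)CC(C)=O)C(=O)C21OCCO1 | intermediate (not isolated)
15 | (10R)-1-bromo-10-(2,4-dimethoxyphenyl)-2,4-dimethoxy-10,11-dihydrospiro[dibenzo[a,d][7]annulene-5,2'-[1,3]dioxolane]-7,9-diol | COc1cc(OC)c2c(c1Br)C[C@H](c1ccc(OC)cc1OC)c1c(O)cc(O)cc1C21OCCO1 | intermediate
16 | (10R)-1-bromo-10-(2,4-dimethoxyphenyl)-2,4,7,9-tetramethoxy-10,11-dihydrospiro[dibenzo[a,d][7]annulene-5,2'-[1,3]dioxolane] | COc1cc(OC)c2c(c1Br)C[C@H](c1ccc(OC)cc1OC)c1c(OC)cc(OC)cc1C21OCCO1 | intermediate (not isolated)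
17 | (10R)-1-bromo-10-(2,4-dimethoxyphenyl)-2,4,7,9-tetramethoxy-10,11-dihydro-5H-dibenzo[a,d][7]annulen-5-one | COc1cc(OC)c2c(c1Br)C[C@H](c1ccc(OC)cc1OC)c1c(OC)cc(OC)cc1C2=O | intermediate
18 | (10R)-1-bromo-10-(2,4-dimethoxyphenyl)-4-hydroxy-2,7,9-trimethoxy-10,11-dihydro-5H-dibenzo[a,d][7]annulen-5-one | COc1cc(O)c2c(c1Br)C[C@H](c1ccc(OC)cc1OC)c1c(OC)cc(OC)cc1C2=O | intermediate
19 | (10R)-1-bromo-10-(2,4-dimethoxyphenyl)-2,7,9-trimethoxy-10,11-dihydro-5H-dibenzo[a,d][7]annulene-4,5-diol (C5 epimers) | COc1cc(O)c2c(c1Br)C[C@H](c1ccc(OC)cc1OC)c1c(OC)cc(OC)cc1C2O | intermediate (not isolated)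
20 | (10R)-1-bromo-10-(2,4-dimethoxyphenyl)-2,7,9-trimethoxy-5-(4-methylbenzenesulfonyl)-10,11-dihydro-5H-dibenzo[a,d][7]annulen-4-ol (C5 epimers) | COc1cc(O)c2c(c1Br)C[C@H](c1ccc(OC)cc1OC)c1c(OC)cc(OC)cc1C2S(=O)(=O)c1ccc(C)cc1 | intermediate
21 | 4-methoxybenzyl bromide | COc1ccc(CBr)cc1 | starting material
22 | tetrahydrothiophene | C1CCSC1 | starting material
23 | 1-(4-methoxybenzyl)tetrahydrothiophen-1-ium bromide | COc1ccc(C[S+]2CCCC2)cc1.[Br-] | intermediate
24 | ortho-quinone methide: (10R)-1-bromo-10-(2,4-dimethoxyphenyl)-2,7,9-trimethoxy-10,11-dihydro-4H-dibenzo[a,d][7]annulen-4-one (C4=O, C4a=C5) | COC1=CC(=O)C2=Cc3cc(OC)cc(OC)c3[C@@H](c3ccc(OC)cc3OC)CC2=C1Br | intermediate (not isolated)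
25 | bromo trans-dihydrobenzofuran (5R,10R,2′R): dibenzosuberane of 17 with O on C4 joined through C2′H(4-methoxyphenyl) to C5; C1–Br, C2–OMe, C7 and C9 OMe, C10 2,4-dimethoxyphenyl; H5 trans to H2′ and trans to H10 | COc1cc2c3c(c1Br)C[C@H](c1ccc(OC)cc1OC)c1c(OC)cc(OC)cc1[C@H]3[C@H](c1ccc(OC)cc1)O2 | intermediate
26 | 3,5-dimethoxybenzoyl chloride | COc1cc(OC)cc(c1)C(=O)Cl | starting material
27 | ketone (5R,10R,2′R): as 25 with a 3,5-dimethoxybenzoyl group on C1 in place of bromine | COc1cc2c3c(c1C(=O)c1cc(OC)cc(OC)c1)C[C@H](c1ccc(OC)cc1OC)c1c(OC)cc(OC)cc1[C@H]3[C@H](c1ccc(OC)cc1)O2 | intermediate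
28 | phenol ketone (5R,10R,2′R): as 27 with OH on C2 | Oc1cc2c3c(c1C(=O)c1cc(OC)cc(OC)c1)C[C@H](c1ccc(OC)cc1OC)c1c(OC)cc(OC)cc1[C@H]3[C@H](c1ccc(OC)cc1)O2 | intermediate
29 | ortho-hydroxybenzhydrol (5R,10R,2′R; carbinol epimers): as 28 with CH(OH)(3,5-dimethoxyphenyl) on C1 | Oc1cc2c3c(c1C(O)c1cc(OC)cc(OC)c1)C[C@H](c1ccc(OC)cc1OC)c1c(OC)cc(OC)cc1[C@H]3[C@H](c1ccc(OC)cc1)O2 | intermediate (not isolated)
30 | sulfone (5R,10R,2′R; sulfone carbon epimers): as 28 with CH(SO2C6H4Me-4)(3,5-dimethoxyphenyl) on C1 | Oc1cc2c3c(c1C(c1cc(OC)cc(OC)c1)S(=O)(=O)c1ccc(C)cc1)C[C@H](c1ccc(OC)cc1OC)c1c(OC)cc(OC)cc1[C@H]3[C@H](c1ccc(OC)cc1)O2 | intermediate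
31 | ortho-quinone methide (5R,10R,2′R): C2=O and C1=CH(3,5-dimethoxyphenyl) on the skeleton of 28 | O=C1C=C2O[C@@H](c3ccc(OC)cc3)[C@@H]3c4cc(OC)cc(OC)c4[C@@H](c4ccc(OC)cc4OC)CC(=C23)C1=Cc1cc(OC)cc(OC)c1 | intermediate (not isolated)
32 | octa-O-methyl ether of the target (5R,10R,2′R,2″R,3″R), both dihydrobenzofurans trans | COc1ccc([C@@H]2Oc3cc4c5c(c3[C@H]2c2cc(OC)cc(OC)c2)C[C@H](c2ccc(OC)cc2OC)c2c(OC)cc(OC)cc2[C@H]5[C@H](c2ccc(OC)cc2)O4)cc1 | intermediate
33 | CNP0154047.1 (5R,10R,2′R,2″R,3″R) | Oc1ccc([C@@H]2Oc3cc4c5c(c3[C@H]2c2cc(O)cc(O)c2)C[C@H](c2ccc(O)cc2O)c2c(O)cc(O)cc2[C@H]5[C@H](c2ccc(O)cc2)O4)cc1 | target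

Total step count: 19. Longest linear sequence: 18 steps (steps 1–12 and 14–19 from compound 1); step 13 is a one-step branch.

Steps most likely to fail

Step 9. Hydroxide may cleave the 2-substituted β-diketone unit of the opened chain (retro-Claisen loss of the acetoacetyl group, or opening of the seven-membered ring) faster than the hindered ring ketone accepts the weakly populated methyl enolate. The fallback sets out from 13 and makes the terminal carbon a far better nucleophile. Deprotonation of the pyranone methyl group with LiN(SiMe3)2 (2 equiv, THF, −78 °C) and quenching with diethyl chlorophosphate should give the pyranone phosphonate F1. Ba(OH)2 in wet THF at room temperature then opens the ring, and the phosphonate carbanion closes ring B by an irreversible intramolecular Horner–Wadsworth–Emmons olefination of the ring ketone; tautomerization returns the route to 15.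

Step 18. The ylide may add to the wrong face of the ortho-quinone methide, or the methide may react through its other double-bond isomer, so that the diastereomeric trans-dihydrobenzofuran prevails; the only control element is the remote C10 aryl group. The fallback sets out from 28 and replaces substrate control by catalyst control. Alkylation of the phenol with 21 (K2CO3, DMF) gives the 4-methoxybenzyl ether F2. Hydrazine hydrate (EtOH, AcOH, reflux) converts the ketone into the hydrazone F3, and MnO2 oxidizes it to the diaryldiazomethane F4. The enantiomer of the chiral dirhodium carboxylate Rh2(PTAD)4 that is matched to a (3″R) product then effects carbene insertion into the benzylic O–CH2 bond and should give the 2″,3″-cis-dihydrobenzofuran F5. A catalytic amount of CF3CO2H in CH2Cl2 epimerizes C2″ through the benzylic cation to the trans isomer, which is 32.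

Step 8. Dimerization of acetylketene and desilylation of the enol ether may outrun cycloaddition at the hindered, trisubstituted enol silane flanked by the quaternary dioxolane carbon. The fallback sets out from 9 and builds the pyranone stepwise. The lithium enolate of 9 (LiN(SiMe3)2, THF, −78 °C) is added to but-2-ynal to give the aldol F6. Dess–Martin oxidation gives the ynone β-diketone F7, and catalytic CF3SO3H in dry CH2Cl2 at 0 °C should bring about 6-endo-dig addition of the ring-ketone enol oxygen to the ynone, which returns the route to 13.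

Further compounds
F1 | step 9 | diethyl phosphonate of 13 (CH2P(O)(OEt)2 in place of the pyranone methyl group; aryl-bearing carbon R) | COc1cc(OC)c2c(c1Br)C[C@H](c1ccc(OC)cc1OC)C1=C(OC(CP(=O)(OCC)OCC)=CC1=O)C21OCCO1
F2 | step 18 | 4-methoxybenzyl ether of 28 at the C2 oxygen (5R,10R,2′R) | COc1ccc(COc2cc3c4c(c2C(=O)c2cc(OC)cc(OC)c2)C[C@H](c2ccc(OC)cc2OC)c2c(OC)cc(OC)cc2[C@H]4[C@H](c2ccc(OC)cc2)O3)cc1
F3 | step 18 | hydrazone of F2 (5R,10R,2′R) | COc1ccc(COc2cc3c4c(c2C(=NN)c2cc(OC)cc(OC)c2)C[C@H](c2ccc(OC)cc2OC)c2c(OC)cc(OC)cc2[C@H]4[C@H](c2ccc(OC)cc2)O3)cc1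
F4 | step 18 | diaryldiazomethane from F3 (5R,10R,2′R) | COc1ccc(COc2cc3c4c(c2C(=[N+]=[N-])c2cc(OC)cc(OC)c2)C[C@H](c2ccc(OC)cc2OC)c2c(OC)cc(OC)cc2[C@H]4[C@H](c2ccc(OC)cc2)O3)cc1
F5 | step 18 | 2″,3″-cis isomer of 32 (5R,10R,2′R,2″S,3″R) | COc1ccc([C@H]2Oc3cc4c5c(c3[C@H]2c2cc(OC)cc(OC)c2)C[C@H](c2ccc(OC)cc2OC)c2c(OC)cc(OC)cc2[C@H]5[C@H](c2ccc(OC)cc2)O4)cc1
F6 | step 8 | aldol of 9 with but-2-ynal: 7-(1-hydroxybut-2-ynyl) derivative of 9 (C8 S; new centres as formed) | COc1cc(OC)c2c(c1Br)C[C@H](c1ccc(OC)cc1OC)C(C(O)C#CC)C(=O)C21OCCO1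
F7 | step 8 | 7-(but-2-ynoyl) derivative of 9 (C8 S; C7 enolized) | COc1cc(OC)c2c(c1Br)C[C@H](c1ccc(OC)cc1OC)C(C(=O)C#CC)C(=O)C21OCCO1
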